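The pyran ring is cut at C4–C4a and O1–C2. The key step exploits that C4a of ring A is ortho to O1 and para to the C7 oxygen, hence the nucleophilic carbon of 2-methoxyresorcinol, and that C4, C3 and C2 are the β, α and carbonyl carbons of an acrolein carrying ring B. One aminocatalytic cascade (Friedel–Crafts addition, enantioselective enamine protonation, lactolisation) should make both bonds, close ring C and set C3 as S. Its precursors are unprotected 2-methoxyresorcinol, whose two reactive carbons are symmetry-equivalent, and 2-(3-benzyloxy-2,4,5-trimethoxyphenyl)acrolein, built from syringol by regiochemically unambiguous substitutions.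

Key step: step 8

Assumption: the sense of induction of the aminocatalyst cannot be predicted for this new substrate pair, so the catalyst antipode that gives the 3S lactol (both antipodes are accessible) is fixed in a first screen and used throughout.

Remark on ring A: in a mono-ether of 2-methoxyresorcinol both free carbons next to an oxygen are activated alike (each ortho to one oxygen and para to the other) and only one of them can lactolise. The free, symmetric diol has a single kind of reactive carbon, so it is used unprotected and the 7-OH is carried through.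

Remark on ring B: a 3-O-benzylated 2,3,6-trimethoxyphenyl ring offers two equally activated carbons to an electrophile, so its formylation would not be selective. Ring B is therefore assembled from syringol, where symmetry (step 2) and the formyl group (step 3) each leave one site open. The C–O coupling follows the olefination so that no free aldehyde meets hot methoxide.

Step 1
Reactants: 1 2,6-dimethoxyphenol (syringol)
Product: 2 2-(benzyloxy)-1,3-dimethoxybenzene
Conditions: BnBr, K2CO3, DMF, 60 °C
Reagents that add atoms: benzyl bromide, BrCc1ccccc1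
Why: Williamson etherification of the only nucleophilic site, the phenoxide, with a reactive benzylic halide.

Step 2
Reactants: 2 2-(benzyloxy)-1,3-dimethoxybenzene
Product: 4 3-(benzyloxy)-2,4-dimethoxybenzaldehyde, via aryl iminium chloride 3 (not isolated)
Conditions: POCl3, DMF, 0 → 80 °C; then aq. NaOAc
Reagents that add atoms: N,N-dimethylformamide, CN(C)C=O; water, O
Why: Vilsmeier–Haack formylation, in which the two carbons flanking the methoxy groups are symmetry-equivalent and each is ortho to one in-plane methoxy and para to the other, whereas C5 is para only to the twisted central benzyloxy group, so a single aldehyde should form as with 1,2,3-trimethoxybenzene.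

Step 3
Reactants: 4 3-(benzyloxy)-2,4-dimethoxybenzaldehyde
Product: 5 3-(benzyloxy)-5-bromo-2,4-dimethoxybenzaldehyde
Conditions: NBS, MeCN, rt, dark
Reagents that add atoms: N-bromosuccinimide, O=C1CCC(=O)N1Br
Why: Electrophilic aromatic bromination should go to C5, which is ortho to the 4-methoxy and para to the 2-methoxy group and meta to the formyl group, while C6 is ortho to the deactivating formyl group.

Step 4
Reactants: 5 3-(benzyloxy)-5-bromo-2,4-dimethoxybenzaldehyde
Product: 6 3-(benzyloxy)-1-bromo-2,4-dimethoxy-5-(2-methoxyethenyl)benzene (E/Z mixture)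
Conditions: MeOCH2PPh3Cl, KOtBu, THF, 0 °C → rt
Reagents that add atoms: (methoxymethyl)triphenylphosphonium chloride, [Cl-].COC[P+](c1ccccc1)(c1ccccc1)c1ccccc1
Why: Wittig olefination of a non-enolisable aldehyde with the methoxymethylene ylide, to which the aryl bromide and the ethers are inert; the alkene geometry is irrelevant because step 6 removes it.

Step 5
Reactants: 6 3-(benzyloxy)-1-bromo-2,4-dimethoxy-5-(2-methoxyethenyl)benzene
Product: 7 3-(benzyloxy)-1,2,4-trimethoxy-5-(2-methoxyethenyl)benzene (E/Z mixture)
Conditions: NaOMe/MeOH, CuBr (10 mol%), DMF, 110 °C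
Reagents that add atoms: sodium methoxide, [Na+].[O-]C
Why: Ullmann-type copper-catalysed methoxylation of an aryl bromide, run on a substrate whose enol ether and benzyl ether are stable to methoxide.

Step 6
Reactants: 7 3-(benzyloxy)-1,2,4-trimethoxy-5-(2-methoxyethenyl)benzene
Product: 8 2-[3-(benzyloxy)-2,4,5-trimethoxyphenyl]acetaldehyde
Conditions: 2 M HCl, THF, 45 °C; crude product used at once
Reagents that add atoms: water, O
Why: Acid hydrolysis of the enol ether (C-protonation, hydration, loss of methanol) should free the homologated aldehyde under conditions that leave aryl methyl and benzyl ethers alone.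

Step 7
Reactants: 8 2-[3-(benzyloxy)-2,4,5-trimethoxyphenyl]acetaldehyde
Product: 9 2-[3-(benzyloxy)-2,4,5-trimethoxyphenyl]prop-2-enal
Conditions: 37% aq. CH2O, pyrrolidine (10 mol%), EtCO2H (10 mol%), i-PrOH, 45 °C; kept cold with BHT and used within hours
Reagents that add atoms: formaldehyde, C=O
Why: Amine-catalysed Mannich condensation and elimination (α-methylenation of an aldehyde), for which the doubly activated benzylic α-CH2 of an arylacetaldehyde is a good substrate.

Step 8
Reactants: 9 2-[3-(benzyloxy)-2,4,5-trimethoxyphenyl]prop-2-enal; 10 2-methoxybenzene-1,3-diol (2-methoxyresorcinol)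
Product: 12 (3S)-3-[3-(benzyloxy)-2,4,5-trimethoxyphenyl]-8-methoxychromane-2,7-diol (C2 anomers), via open-chain hydroxy aldehyde 11 (not isolated)
Conditions: 10 (2 equiv), slow addition of 9; chiral primary–tertiary diamine·TfOH (tert-leucine-derived N1,N1-diethyl-3,3-dimethylbutane-1,2-diamine, 3S-selective antipode, 20 mol%), CHCl3, 0 °C
Reagents that add atoms: none
Why: Proposed new method: the primary amine condenses with the α-branched enal 9 to an iminium ion whose unhindered methylene is attacked by C4 of resorcinol 10 (Friedel–Crafts conjugate addition, C4–C4a), the resulting aryl-conjugated enamine is protonated at the α-carbon by the catalyst's ammonium N–H, and hydrolysis releases aldehyde 11, which the adjacent phenol traps at once (O1–C2). The closest known reaction types are primary-amine-catalysed Friedel–Crafts additions of indoles to α-substituted acroleins that end in an enantioselective protonation, and aminocatalytic annulations of naphthols and electron-rich phenols with enals to chroman-2-ols. The pyran ring closes by 6-exo-trig addition of the phenol oxygen to the aldehyde carbonyl. C3 is set under catalyst control in the protonation, the proton reaching one enamine face inside the chiral ammonium/triflate ion pair, whereas C2 forms as an uncontrolled anomeric mixture that step 9 erases. The step needs C- over O-alkylation, a single ring carbon, mono-alkylation and no enolisation of the product: oxa-Michael addition is reversible and drains into the carbon pathway, C4 and C6 of 10 are symmetry-equivalent with a hydroxyl next to each (C5 is meta to both), so every C-alkylation leads to the same lactol, and lactolisation turns that hydroxyl into a less donating acetal oxygen (10 is also used in excess) and masks the α-aryl aldehyde.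

Step 9
Reactants: 12 (3S)-3-[3-(benzyloxy)-2,4,5-trimethoxyphenyl]-8-methoxychromane-2,7-diol
Product: 13 (3S)-3-[3-(benzyloxy)-2,4,5-trimethoxyphenyl]-8-methoxychroman-7-ol
Conditions: Et3SiH, BF3·OEt2, CH2Cl2, −78 → −40 °C
Reagents that add atoms: none
Why: Ionic hydrogenation of a lactol, in which BF3 ionises the anomeric hydroxyl to the 2-chromanyl oxocarbenium ion and triethylsilane should reduce it at low temperature faster than it can lose the C3 proton, so the C3 configuration, the benzyl ether and the free 7-OH are kept.

Step 10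
Reactants: 13 (3S)-3-[3-(benzyloxy)-2,4,5-trimethoxyphenyl]-8-methoxychroman-7-ol
Product: 14 (3S)-3-(3-hydroxy-2,4,5-trimethoxyphenyl)-8-methoxychroman-7-ol (target)
Conditions: H2 (1 atm), 10% Pd/C, EtOAc–MeOH, rt
Reagents that add atoms: none
Why: Catalytic hydrogenolysis of the aryl benzyl ether, which should leave the chroman C–O and C–C bonds and the C3 centre untouched.

Compound list
1 | 2,6-dimethoxyphenol (syringol) | COc1cccc(OC)c1O | starting material
2 | 2-(benzyloxy)-1,3-dimethoxybenzene | COc1cccc(OC)c1OCc1ccccc1 | intermediate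
3 | N-[3-(benzyloxy)-2,4-dimethoxybenzylidene]-N-methylmethanaminium chloride | C[N+](C)=Cc1ccc(OC)c(OCc2ccccc2)c1OC.[Cl-] | intermediate (not isolated)
4 | 3-(benzyloxy)-2,4-dimethoxybenzaldehyde | COc1ccc(C=O)c(OC)c1OCc1ccccc1 | intermediate
5 | 3-(benzyloxy)-5-bromo-2,4-dimethoxybenzaldehyde | COc1c(Br)cc(C=O)c(OC)c1OCc1ccccc1 | intermediate
6 | 3-(benzyloxy)-1-bromo-2,4-dimethoxy-5-(2-methoxyethenyl)benzene, E/Z mixture | COC=Cc1cc(Br)c(OC)c(OCc2ccccc2)c1OC | intermediate
7 | 3-(benzyloxy)-1,2,4-trimethoxy-5-(2-methoxyethenyl)benzene, E/Z mixture | COC=Cc1cc(OC)c(OC)c(OCc2ccccc2)c1OC | intermediate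
8 | 2-[3-(benzyloxy)-2,4,5-trimethoxyphenyl]acetaldehyde | O=CCc1cc(OC)c(OC)c(OCc2ccccc2)c1OC | intermediate
9 | 2-[3-(benzyloxy)-2,4,5-trimethoxyphenyl]prop-2-enal | C=C(C=O)c1cc(OC)c(OC)c(OCc2ccccc2)c1OC | intermediate
10 | 2-methoxybenzene-1,3-diol (2-methoxyresorcinol) | COc1c(O)cccc1O | starting material
11 | (2S)-2-[3-(benzyloxy)-2,4,5-trimethoxyphenyl]-3-(2,4-dihydroxy-3-methoxyphenyl)propanal | COc1cc([C@@H](C=O)Cc2ccc(O)c(OC)c2O)c(OC)c(OCc2ccccc2)c1OC | intermediate (not isolated)
12 | (3S)-3-[3-(benzyloxy)-2,4,5-trimethoxyphenyl]-8-methoxychromane-2,7-diol, mixture of C2 anomers | COc1cc([C@H]2C(O)Oc3c(ccc(O)c3OC)C2)c(OC)c(OCc2ccccc2)c1OC | intermediate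
13 | (3S)-3-[3-(benzyloxy)-2,4,5-trimethoxyphenyl]-8-methoxychroman-7-ol | COc1cc([C@H]2COc3c(ccc(O)c3OC)C2)c(OC)c(OCc2ccccc2)c1OC | intermediate
14 | (3S)-3-(3-hydroxy-2,4,5-trimethoxyphenyl)-8-methoxychroman-7-ol | COc1cc([C@H]2COc3c(ccc(O)c3OC)C2)c(OC)c(O)c1OC | target

Total step count: 10. Longest linear sequence: 10 steps (1 → 14); 10 is bought and enters at step 8.

Steps most likely to fail

Step 8. The enamine may be protonated with poor facial selectivity, a racemic acid-catalysed background addition may compete, or the resorcinol may be alkylated twice. The fallback uses established auxiliary chemistry, sets out from 8 and 10 and rejoins the route at 14. Pinnick oxidation of 8 (NaClO2, NaH2PO4, 2-methyl-2-butene) should give 2-[3-(benzyloxy)-2,4,5-trimethoxyphenyl]acetic acid F1. Its pivaloyl mixed anhydride is coupled with lithiated (S)-4-benzyloxazolidin-2-one to give the N-arylacetyl oxazolidinone F2. In parallel, 10 is dibenzylated (BnBr, K2CO3) to 1,3-bis(benzyloxy)-2-methoxybenzene F3, formylated (POCl3, DMF) to 2,4-bis(benzyloxy)-3-methoxybenzaldehyde F4, reduced (NaBH4) to [2,4-bis(benzyloxy)-3-methoxyphenyl]methanol F5 and converted (PBr3) into 1,3-bis(benzyloxy)-4-(bromomethyl)-2-methoxybenzene F6. Evans alkylation of the sodium Z-enolate of F2 (NaHMDS, THF, −78 °C) with F6, the electrophile entering opposite to the benzyl group of the auxiliary, should give the (S)-configured alkylated imide F7. LiBH4 then releases the auxiliary and gives the primary alcohol F8. Hydrogenolysis (H2, Pd/C) removes the three benzyl ethers to give the triphenolic alcohol F9. An intramolecular Mitsunobu etherification (PPh3, DIAD, THF, high dilution) by the one phenol that can reach the CH2OH through a six-membered ring gives 14.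

Step 9. The C3 configuration may be lost if the oxocarbenium ion is deprotonated to the 4H-chromene enol ether, or if the lactol opens and enolises under acid. The cation may also be captured by the electron-rich ring A of a second molecule. The fallback sets out from 12 and rejoins at 13 without passing through a cation. NaBH4 (MeOH–THF, 0 °C) reduces the open-chain tautomer to 4-[(2S)-2-[3-(benzyloxy)-2,4,5-trimethoxyphenyl]-3-hydroxypropyl]-2-methoxybenzene-1,3-diol F10. A Mitsunobu cyclisation (PPh3, DIAD, THF) of the ortho phenol onto the primary alcohol then gives 13.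

Step 7. The arylacetaldehyde may self-condense under the amine catalyst, and the electron-rich 2-arylacrolein may dimerise (hetero-Diels–Alder) or polymerise on concentration. The fallback sets out from 5 and rejoins at 9; it swaps the roles of the two ring positions and delivers the enal from a storable acetal. Baeyer–Villiger oxidation of 5 (mCPBA, CH2Cl2) and hydrolysis of the formate (aq. NaOH) should give 3-(benzyloxy)-5-bromo-2,4-dimethoxyphenol F11. O-Methylation (MeI, K2CO3, acetone) gives 3-(benzyloxy)-1-bromo-2,4,5-trimethoxybenzene F12. Bromine–lithium exchange (n-BuLi, THF, −78 °C), B(Oi-Pr)3 and aqueous work-up give [3-(benzyloxy)-2,4,5-trimethoxyphenyl]boronic acid F13. Suzuki–Miyaura coupling with 2-bromoacrolein diethyl acetal (Pd(OAc)2/SPhos, K3PO4, toluene–water) gives 3-(benzyloxy)-1-(3,3-diethoxyprop-1-en-2-yl)-2,4,5-trimethoxybenzene F14. Mild hydrolysis (PPTS, acetone–water) just before step 8 gives 9.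

Further compounds
F1 | step 8 | 2-[3-(benzyloxy)-2,4,5-trimethoxyphenyl]acetic acid | OC(=O)Cc1cc(OC)c(OC)c(OCc2ccccc2)c1OC
F2 | step 8 | (4S)-4-benzyl-3-{2-[3-(benzyloxy)-2,4,5-trimethoxyphenyl]acetyl}oxazolidin-2-one | O=C(Cc1cc(OC)c(OC)c(OCc2ccccc2)c1OC)N1C(=O)OC[C@@H]1Cc1ccccc1
F3 | step 8 | 1,3-bis(benzyloxy)-2-methoxybenzene | COc1c(OCc2ccccc2)cccc1OCc1ccccc1
F4 | step 8 | 2,4-bis(benzyloxy)-3-methoxybenzaldehyde | COc1c(OCc2ccccc2)ccc(C=O)c1OCc1ccccc1
F5 | step 8 | [2,4-bis(benzyloxy)-3-methoxyphenyl]methanol | COc1c(OCc2ccccc2)ccc(CO)c1OCc1ccccc1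
F6 | step 8 | 1,3-bis(benzyloxy)-4-(bromomethyl)-2-methoxybenzene | COc1c(OCc2ccccc2)ccc(CBr)c1OCc1ccccc1
F7 | step 8 | (4S)-4-benzyl-3-{(2S)-2-[3-(benzyloxy)-2,4,5-trimethoxyphenyl]-3-[2,4-bis(benzyloxy)-3-methoxyphenyl]propanoyl}oxazolidin-2-one | COc1cc([C@H](Cc2ccc(OCc3ccccc3)c(OC)c2OCc2ccccc2)C(=O)N2C(=O)OC[C@@H]2Cc2ccccc2)c(OC)c(OCc2ccccc2)c1OC
F8 | step 8 | (2S)-2-[3-(benzyloxy)-2,4,5-trimethoxyphenyl]-3-[2,4-bis(benzyloxy)-3-methoxyphenyl]propan-1-ol | COc1cc([C@H](Cc2ccc(OCc3ccccc3)c(OC)c2OCc2ccccc2)CO)c(OC)c(OCc2ccccc2)c1OC
F9 | step 8 | 4-[(2S)-3-hydroxy-2-(3-hydroxy-2,4,5-trimethoxyphenyl)propyl]-2-methoxybenzene-1,3-diol | COc1cc([C@H](Cc2ccc(O)c(OC)c2O)CO)c(OC)c(O)c1OC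
F10 | step 9 | 4-[(2S)-2-[3-(benzyloxy)-2,4,5-trimethoxyphenyl]-3-hydroxypropyl]-2-methoxybenzene-1,3-diol | COc1cc([C@H](Cc2ccc(O)c(OC)c2O)CO)c(OC)c(OCc2ccccc2)c1OC
F11 | step 7 | 3-(benzyloxy)-5-bromo-2,4-dimethoxyphenol | COc1c(Br)cc(O)c(OC)c1OCc1ccccc1
F12 | step 7 | 3-(benzyloxy)-1-bromo-2,4,5-trimethoxybenzene | COc1cc(Br)c(OC)c(OCc2ccccc2)c1OC
F13 | step 7 | [3-(benzyloxy)-2,4,5-trimethoxyphenyl]boronic acid | COc1cc(B(O)O)c(OC)c(OCc2ccccc2)c1OC
F14 | step 7 | 3-(benzyloxy)-1-(3,3-diethoxyprop-1-en-2-yl)-2,4,5-trimethoxybenzene | CCOC(OCC)C(=C)c1cc(OC)c(OC)c(OCc2ccccc2)c1OC
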